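## Retrosynthetic overview
1. The target comes from one global hydride reduction of a bis(dihydrobenzofuran) triester whose ring A phenol is masked as a mesitoate.
2. Both dihydrobenzofuran rings come from a double oxidative ring contraction of a (2R,2'R)-bis-flavanone (ionic 1,2-aryl shift from C4 to C3, PhI(OAc)2/HC(OMe)3). C2 and C2' are carried over; C3 and C3' are set trans.
3. Both chromanone rings come from one double enantioselective oxa-Michael cyclisation of a linear bis(2'-hydroxychalcone).
4. The bis-chalcone comes from two ordered Claisen–Schmidt condensations of O-mesitoylvanillin, 5-acetylvanillin and methyl 5-acetylferulate.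
5. All three arenes come from catechol via guaiacol and vanillin, with small C1–C3 pieces added. Ring order: arenes as given, then two six-membered O-rings together, then both contracted to five-membered rings together.

The pseudoenantiomer of the squaramide catalyst that gives the R centres in step 9 is assigned by a test reaction.

## Route

Step 1
Reactants: 1 catechol
Product: 2 guaiacol
Conditions: MeI (1.0 equiv), K2CO3 (1.0 equiv), acetone, reflux
Reagents that add atoms: iodomethane CI
Why: Williamson ether synthesis in which one equivalent of base forms only the hydrogen-bond-stabilised monoanion, so methylation stops mainly at the monoether and traces of veratrole and catechol are removed by extraction and distillation.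

Step 2
Reactants: 2 guaiacol; 3 glyoxylic acid
Product: 5 vanillin, via vanillylmandelic acid 4 (not isolated)
Conditions: NaOH, H2O, 30 °C; then CuSO4 (5 mol%), air, NaOH, 95 °C; then H2SO4 to pH 3
Reagents that add atoms: none
Why: Electrophilic hydroxyalkylation of the phenoxide para to the oxygen, followed by copper-catalysed aerobic oxidative decarboxylation of the mandelic acid (the industrial vanillin sequence); no stereocentre survives.

Step 3
Reactants: 5 vanillin
Product: 6 5-bromovanillin
Conditions: Br2 (1.05 equiv), AcOH, rt
Reagents that add atoms: bromine BrBr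
Why: Electrophilic aromatic bromination, where the position ortho to the free OH is the only strongly activated one because the para position carries the formyl group.

Step 4
Reactants: 6 5-bromovanillin; 7 butyl vinyl ether
Product: 9 5-acetylvanillin, via butyl enol ether 8 (not isolated)
Conditions: Pd(OAc)2 (3 mol%), dppp (6 mol%), K2CO3, DMF–H2O 4:1, 90 °C; then 2 M HCl, rt
Reagents that add atoms: water O
Why: Heck reaction on the cationic pathway, in which the chelating diphosphine and the polar aqueous medium send the aryl group to the internal carbon of the electron-rich alkene and acid then hydrolyses the enol ether to the methyl ketone.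

Step 5
Reactants: 9 5-acetylvanillin; 10 monomethyl malonate
Product: 11 methyl 5-acetylferulate
Conditions: pyridine, piperidine (10 mol%), 70 °C
Reagents that add atoms: none
Why: Knoevenagel–Doebner condensation, in which the aldehyde (as its iminium ion) reacts far faster than the hydrogen-bonded aryl methyl ketone and decarboxylative elimination gives only the E-cinnamate.

Step 6
Reactants: 5 vanillin
Product: 12 O-mesitoylvanillin
Conditions: 2,4,6-trimethylbenzoyl chloride, K2CO3, acetone, reflux
Reagents that add atoms: 2,4,6-trimethylbenzoyl chloride Cc1cc(C)c(C(=O)Cl)c(C)c1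
Why: Phenoxide O-acylation; the mesitoate is chosen because its flanking methyl groups block hydroxide attack in step 7, it resists acid and oxidant, it lowers the migratory aptitude of ring A in step 10, and it still falls to hydride in step 11.

Step 7
Reactants: 12 O-mesitoylvanillin; 9 5-acetylvanillin
Product: 13 chalcone aldehyde
Conditions: KOH (4 equiv), EtOH–H2O, 0 °C to rt; then 1 M HCl
Reagents that add atoms: none
Why: Claisen–Schmidt condensation, in which 9 is present as a phenoxide whose para-formyl group is a vinylogous carboxylate and no longer an electrophile, so its ketone enolate adds only to the non-phenolic aldehyde 12 and E1cB loss of water gives the E-enone.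

Step 8
Reactants: 13 chalcone aldehyde; 11 methyl 5-acetylferulate
Product: 14 bis-chalcone
Conditions: BF3·OEt2 (50 mol%), 1,4-dioxane, rt
Reagents that add atoms: none
Why: Lewis acid-catalysed Claisen–Schmidt condensation, in which the formyl group of 13 is a normal electrophile without base, 11 is the only enolisable ketone and 13 the only aldehyde, so a single E-configured cross product forms and all esters survive.

Step 9
Reactants: 14 bis-chalcone
Product: 15 (2R,2'R)-bis-flavanone
Conditions: 9-amino-9-deoxy-epi-quinine or -epi-quinidine 3,5-bis(trifluoromethyl)phenyl squaramide (20 mol%, the pseudoenantiomer that delivers 2R,2'R), CH2Cl2–toluene 1:1, −20 °C, 72 h; cold 1 M HCl wash, short silica plug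
Reagents that add atoms: none
Why: Proposed new method: a double, catalyst-controlled 6-endo-trig oxa-Michael cyclisation of an unactivated bis(2'-hydroxychalcone), in which the quinuclidine nitrogen deprotonates each phenol (acidified by its ortho-acyl and para-vinylogous acceptor), the squaramide N–H pair binds the s-cis enone carbonyl and the ion-paired phenoxide closes on the Re face of each β-carbon to set C2 and C2' as R; at −20 °C the weak base does not remove the C3–H of the product, so closure stays under kinetic control, the two independent events amplify the ee of the (R,R) isomer (Horeau effect) and the mixed diastereomers are removed on silica; the closest known reaction type is the cinchona thiourea-catalysed oxa-Michael cyclisation of α-carboxylate-activated 2'-hydroxychalcones to flavanones.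

Step 10
Reactants: 15 (2R,2'R)-bis-flavanone
Product: 17 bis(dihydrobenzofuran) triester (2R,3R,2'R,3'R), via bis(enol ether) 16 (not isolated)
Conditions: HC(OMe)3 (solvent), conc. H2SO4 (20 mol%), rt, 30 min; then PhI(OAc)2 (2.2 equiv), rt, 2 h
Reagents that add atoms: trimethyl orthoformate COC(OC)OC
Why: Oxidative ring contraction of flavanones by a 1,2-aryl shift, in which the trivalent iodine electrophile attacks each enol ether at C3 anti to the 2-aryl group, methanol adds at C4, and the benzo carbon C4a migrates from C4 to C3 antiperiplanar to the departing iodobenzene, so each pyranone contracts to a dihydrobenzofuran ester, C2 is untouched and the new C3 centre is trans (also the thermodynamic arrangement), while the far less nucleophilic cinnamate and the mesitoate are left alone.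

Step 11
Reactants: 17 bis(dihydrobenzofuran) triester
Product: 18 target CNP0250921.1
Conditions: i-Bu2AlH (DIBAL-H, 12 equiv), toluene–CH2Cl2, −78 °C to rt; aq. potassium sodium tartrate
Reagents that add atoms: none
Why: 1,2-selective ester reduction that turns the three methyl esters into CH2OH groups, cleaves the aryl mesitoate by hydride delivery from the carbonyl-bound aluminium, leaves the cinnamyl double bond alone even at rt, and touches no stereocentre.

## Compound list
1 | catechol (benzene-1,2-diol) | Oc1ccccc1O | starting material
2 | guaiacol (2-methoxyphenol) | COc1ccccc1O | intermediate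
3 | glyoxylic acid | O=CC(=O)O | starting material
4 | vanillylmandelic acid (racemic 2-hydroxy-2-(4-hydroxy-3-methoxyphenyl)acetic acid) | COc1cc(C(O)C(=O)O)ccc1O | intermediate
5 | vanillin (4-hydroxy-3-methoxybenzaldehyde) | COc1cc(C=O)ccc1O | intermediate
6 | 5-bromovanillin (3-bromo-4-hydroxy-5-methoxybenzaldehyde) | COc1cc(C=O)cc(Br)c1O | intermediate
7 | butyl vinyl ether | C=COCCCC | starting material
8 | 3-(1-butoxyethenyl)-4-hydroxy-5-methoxybenzaldehyde | C=C(OCCCC)c1cc(C=O)cc(OC)c1O | intermediate
9 | 5-acetylvanillin (3-acetyl-4-hydroxy-5-methoxybenzaldehyde) | CC(=O)c1cc(C=O)cc(OC)c1O | intermediate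
10 | monomethyl malonate (3-methoxy-3-oxopropanoic acid) | COC(=O)CC(=O)O | starting material
11 | methyl (E)-3-(3-acetyl-4-hydroxy-5-methoxyphenyl)prop-2-enoate (methyl 5-acetylferulate) | COC(=O)/C=C/c1cc(OC)c(O)c(C(C)=O)c1 | intermediate
12 | 4-formyl-2-methoxyphenyl 2,4,6-trimethylbenzoate (O-mesitoylvanillin) | COc1cc(C=O)ccc1OC(=O)c2c(C)cc(C)cc2C | intermediate
13 | 4-[(E)-3-(5-formyl-2-hydroxy-3-methoxyphenyl)-3-oxoprop-1-enyl]-2-methoxyphenyl 2,4,6-trimethylbenzoate (chalcone aldehyde) | COc1cc(/C=C/C(=O)c2cc(C=O)cc(OC)c2O)ccc1OC(=O)c3c(C)cc(C)cc3C | intermediate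
14 | all-E bis-chalcone: 13 extended at its formyl carbon by the acetyl group of 11 to a second enone | COc1cc(/C=C/C(=O)c2cc(/C=C/C(=O)c3cc(/C=C/C(=O)OC)cc(OC)c3O)cc(OC)c2O)ccc1OC(=O)c4c(C)cc(C)cc4C | intermediate
15 | methyl (E)-3-{(2R)-8-methoxy-2-[(2R)-8-methoxy-2-(3-methoxy-4-mesitoyloxyphenyl)-4-oxochroman-6-yl]-4-oxochroman-6-yl}prop-2-enoate | COc1cc([C@H]2CC(=O)c3cc([C@H]4CC(=O)c5cc(/C=C/C(=O)OC)cc(OC)c5O4)cc(OC)c3O2)ccc1OC(=O)c6c(C)cc(C)cc6C | intermediate
16 | (2R,2'R)-bis(4-methoxy-2H-chromene), the double methyl enol ether of 15 | COc1cc([C@H]2C=C(OC)c3cc([C@H]4C=C(OC)c5cc(/C=C/C(=O)OC)cc(OC)c5O4)cc(OC)c3O2)ccc1OC(=O)c6c(C)cc(C)cc6C | intermediate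
17 | methyl (2R,3R)-7-methoxy-5-[(E)-3-methoxy-3-oxoprop-1-enyl]-2-[(2R,3R)-7-methoxy-3-methoxycarbonyl-2-(3-methoxy-4-mesitoyloxyphenyl)-2,3-dihydrobenzofuran-5-yl]-2,3-dihydrobenzofuran-3-carboxylate (both rings trans) | COc1cc([C@@H]2Oc3c(OC)cc([C@@H]4Oc5c(OC)cc(/C=C/C(=O)OC)cc5[C@H]4C(=O)OC)cc3[C@H]2C(=O)OC)ccc1OC(=O)c6c(C)cc(C)cc6C | intermediate
18 | CNP0250921.1, (2R,3S,2'R,3'S)-triol phenol, both dihydrobenzofurans trans, E-cinnamyl alcohol | COc1cc([C@@H]2Oc3c(OC)cc([C@@H]4Oc5c(OC)cc(/C=C/CO)cc5[C@H]4CO)cc3[C@H]2CO)ccc1O | target

## Step count and risks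
Total step count: 11. Longest linear sequence: 9 (steps 1, 2, 3, 4, 7, 8, 9, 10, 11; the branch through step 5 is equally long).

**Step 9, the proposed new step.** The cyclisation is reversible and the phenoxides are good leaving groups, so conversion or ee may be poor.
- The fallback uses known chemistry. It sets out from 14 and comes back at 15.
- 14 is cyclised without stereocontrol (NaOAc, MeOH, reflux) to the four-isomer mixture of the bis-flavanone F1.
- F1 is then resolved by the established kinetic resolution of flavanones through asymmetric transfer hydrogenation (RuCl(p-cymene)[(S,S)-TsDPEN], HCO2H–Et3N, EtOAc, rt).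
- Every S-configured chromanone is reduced to its cis-flavan-4-ol. The (S,S) isomer gives the bis(flavan-4-ol) F2, and the mixed isomers give the ring A-side mono-alcohol F3 and the cinnamate-side mono-alcohol F4.
- Only (R,R)-15 keeps both ketones and is separated on silica, with a ceiling of 25%.

**Step 10, the double ring contraction.** Possible failure modes are a 2,3-shift of the electron-rich middle ring to an isoflavone, dehydrogenation to a flavone, attack on the cinnamate, and acid-induced opening at C2.
- The fallback sets out from 15 and comes back at 17. It replaces the iodane by a halide leaving group.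
- α-Bromination with CuBr2 (EtOAc–CHCl3, reflux) gives the trans,trans-3,3'-dibromobis-flavanone F5.
- The silver-assisted 1,2-aryl shift of α-bromo aryl ketones (AgBF4, HC(OMe)3–MeOH, 60 °C) then contracts both rings with inversion at C3.

**Step 7, the chemoselective condensation.** 9 may self-condense, or the aryl ester may be lost in KOH.
- The fallback sets out from 6 and 11 and comes back at 14, bypassing 13. The order of bond formation is changed so that no compound ever carries a free acetyl group and a free formyl group together.
- 11 and 6 are condensed with BF3·OEt2 in dioxane to the bromo chalcone F6.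
- The Heck reaction of step 4 with 7 gives the butyl enol ether F7, which is hydrolysed with HCl to the acetyl chalcone F8.
- F8 is condensed with 12 under BF3·OEt2 to give 14.

## Further compounds
F1 | step 9 | bis-flavanone of constitution 15 as the mixture of its four stereoisomers | COc1cc(C2CC(=O)c3cc(C4CC(=O)c5cc(/C=C/C(=O)OC)cc(OC)c5O4)cc(OC)c3O2)ccc1OC(=O)c6c(C)cc(C)cc6C
F2 | step 9 | (2S,4S,2'S,4'S)-bis(cis-flavan-4-ol) | COc1cc([C@@H]2C[C@H](O)c3cc([C@@H]4C[C@H](O)c5cc(/C=C/C(=O)OC)cc(OC)c5O4)cc(OC)c3O2)ccc1OC(=O)c6c(C)cc(C)cc6C
F3 | step 9 | (2S,4S)-flavan-4-ol on the ring A side, (2'R)-flavanone on the cinnamate side | COc1cc([C@@H]2C[C@H](O)c3cc([C@H]4CC(=O)c5cc(/C=C/C(=O)OC)cc(OC)c5O4)cc(OC)c3O2)ccc1OC(=O)c6c(C)cc(C)cc6C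
F4 | step 9 | (2R)-flavanone on the ring A side, (2'S,4'S)-flavan-4-ol on the cinnamate side | COc1cc([C@H]2CC(=O)c3cc([C@@H]4C[C@H](O)c5cc(/C=C/C(=O)OC)cc(OC)c5O4)cc(OC)c3O2)ccc1OC(=O)c6c(C)cc(C)cc6C
F5 | step 10 | (2S,3S,2'S,3'S)-trans,trans-3,3'-dibromobis-flavanone | COc1cc([C@H]2[C@H](Br)C(=O)c3cc([C@H]4[C@H](Br)C(=O)c5cc(/C=C/C(=O)OC)cc(OC)c5O4)cc(OC)c3O2)ccc1OC(=O)c6c(C)cc(C)cc6C
F6 | step 7 | methyl (E)-3-{3-[(E)-3-(3-bromo-4-hydroxy-5-methoxyphenyl)prop-2-enoyl]-4-hydroxy-5-methoxyphenyl}prop-2-enoate | COC(=O)/C=C/c1cc(OC)c(O)c(C(=O)/C=C/c2cc(Br)c(O)c(OC)c2)c1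
F7 | step 7 | 1-butoxyethenyl analogue of F6 (bromine replaced) | COC(=O)/C=C/c1cc(OC)c(O)c(C(=O)/C=C/c2cc(C(=C)OCCCC)c(O)c(OC)c2)c1
F8 | step 7 | acetyl analogue of F6 (bromine replaced by acetyl) | COC(=O)/C=C/c1cc(OC)c(O)c(C(=O)/C=C/c2cc(C(C)=O)c(O)c(OC)c2)c1
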